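**Strategy**

Lactone numbering: O1, C2 (C=O), C3 (C–OMe), C4 (C–aryl), C5 (quaternary). The disconnection is C2–C3. It exploits C4 as the β-carbon of the enoate O=C2–C3=C4: with OH in place of the aryl group the ring is a 3-methoxytetronic acid and C2–C3 is a Claisen bond. The precursor is an open (R)-α-hydroxy-β-keto ester with C2 as a 4-nitrophenyl carbonate on O1 and C3 as the CH2 of a methoxymethyl ketone. Magnesium soft enolisation closes the ring in one operation; the C4 enol then becomes a triflate for Suzuki–Miyaura arylation. C5 is set by catalytic asymmetric α-hydroxylation.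

Key step: step 6

Abbreviations: prenyl = 3-methylbut-2-en-1-yl; TIPS = triisopropylsilyl; TBS = tert-butyldimethylsilyl.

The ligand in step 4 is used as the enantiomer that directs oxygen transfer to the face that gives the (R)-alcohol 8.

**Route**

Step 1
Reactants: 1 4-hydroxybenzaldehyde; 2 prenyl bromide (1-bromo-3-methylbut-2-ene)
Product: 3 4-hydroxy-3-prenylbenzaldehyde
Conditions: KOH (1.1 equiv), H2O, rt, 24 h
Reagents that add atoms: none
Why: Ortho C-alkylation of the phenoxide (the para position is blocked by the formyl group) is favoured in water, where hydrogen bonding shields the oxygen, and the O-prenyl ether formed alongside is removed by chromatography.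

Step 2
Reactants: 3 4-hydroxy-3-prenylbenzaldehyde
Product: 4 3-prenyl-4-(TIPS-oxy)benzaldehyde
Conditions: TIPSCl, imidazole, DMF, rt
Reagents that add atoms: triisopropylsilyl chloride CC(C)[Si](Cl)(C(C)C)C(C)C
Why: Imidazole-promoted silyl ether formation masks the phenol against the chloroformate, the triflic anhydride and the bases used later, and the bulky silyl ether should survive every step up to the fluoride treatment.

Step 3
Reactants: 4 3-prenyl-4-(TIPS-oxy)benzaldehyde; 5 methyl 4-methoxy-3-oxobutanoate
Product: 7 methyl 4-methoxy-3-oxo-2-[3-prenyl-4-(TIPS-oxy)benzyl]butanoate (racemic), via alkylidene keto ester 6 (not isolated)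
Conditions: L-proline (20 mol %), diethyl 2,6-dimethyl-1,4-dihydropyridine-3,5-dicarboxylate (Hantzsch ester, 1.1 equiv), EtOH, rt to 40 °C
Reagents that add atoms: none
Why: Organocatalytic reductive alkylation, in which Knoevenagel condensation at the doubly activated CH2 of the keto ester gives the alkylidene keto ester and its electron-poor C=C then accepts hydride from the dihydropyridine, while the prenyl alkene and the carbonyl groups are not reduced and the new, labile stereocentre is left racemic.

Step 4
Reactants: 7 methyl 4-methoxy-3-oxo-2-[3-prenyl-4-(TIPS-oxy)benzyl]butanoate (racemic)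
Product: 8 methyl (2R)-2-hydroxy-4-methoxy-3-oxo-2-[3-prenyl-4-(TIPS-oxy)benzyl]butanoate
Conditions: Ni(ClO4)2·6H2O (10 mol %), 4,6-dibenzofurandiyl-2,2'-bis(4-phenyloxazoline) (11 mol %; whichever enantiomer leads to the (R)-alcohol), racemic 2-(phenylsulfonyl)-3-phenyloxaziridine (1.2 equiv), 4 Å molecular sieves, CH2Cl2, rt
Reagents that add atoms: 2-(phenylsulfonyl)-3-phenyloxaziridine O=S(=O)(c1ccccc1)N1OC1c1ccccc1
Why: Catalytic asymmetric α-hydroxylation of a β-keto ester, in which the divalent nickel bis(oxazoline) complex binds the substrate as a two-point enolate and leaves one face open to electrophilic oxygen transfer from the oxaziridine, so that the tertiary alcohol (C5 of the later lactone) is set as (R) by the ligand, while the prenyl alkene is not epoxidised by this oxidant at room temperature.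

Step 5
Reactants: 8 methyl (2R)-2-hydroxy-4-methoxy-3-oxo-2-[3-prenyl-4-(TIPS-oxy)benzyl]butanoate
Product: 9 methyl (2R)-4-methoxy-2-[(4-nitrophenoxy)carbonyloxy]-3-oxo-2-[3-prenyl-4-(TIPS-oxy)benzyl]butanoate
Conditions: LiN(SiMe3)2 (1.05 equiv), THF, −78 °C; then 4-nitrophenyl chloroformate (1.2 equiv), −78 to −20 °C
Reagents that add atoms: 4-nitrophenyl chloroformate O=C(Cl)Oc1ccc(cc1)[N+](=O)[O-]
Why: Mixed carbonate formation by O-acylation of an alkoxide with an aryl chloroformate, relying on the tertiary hydroxyl between two carbonyl groups being far more acidic than the ketone CH2, so that one equivalent of amide base at −78 °C gives only the alkoxide, which is trapped before retro-Claisen or α-ketol pathways set in.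

Step 6
Reactants: 9 methyl (2R)-4-methoxy-2-[(4-nitrophenoxy)carbonyloxy]-3-oxo-2-[3-prenyl-4-(TIPS-oxy)benzyl]butanoate
Product: 10 methyl (2R)-3-hydroxy-4-methoxy-5-oxo-2-[3-prenyl-4-(TIPS-oxy)benzyl]-2,5-dihydrofuran-2-carboxylate (3-methoxytetronic acid; lactone numbering: 3-OMe, 4-OH, C5 quaternary)
Conditions: MgBr2·OEt2 (2.5 equiv), i-Pr2NEt (3 equiv), CH2Cl2, 0 °C to rt; cold 1 M HCl work-up
Reagents that add atoms: none
Why: MgBr2 chelates the α-methoxy ketone so that i-Pr2NEt can remove a C3 proton (soft enolisation), the enolate carbon C3 adds to the carbonyl C2 of the neighbouring 4-nitrophenyl carbonate, and the tetrahedral intermediate ejects 4-nitrophenoxide, a far better leaving group than the ring oxygen O1, so the ring stays closed and the new bond is C2–C3. The closest known reaction types are the intramolecular Claisen (Dieckmann) condensation that gives tetronic acids and the soft-enolisation C-acylation of ketones with activated aryl esters. The lactone ring O1–C2–C3–C4–C5 closes in the 5-(enolendo)-exo-trig mode, the same mode as in Dieckmann closures to tetronic acids and in aldol closures of 1,4-diketones. No stereocentre is formed, and C5 is quaternary, carries no acidic hydrogen and keeps its (R) configuration. The step needs C- over O-acylation of the enolate (O-attack would close a five-membered enol carbonate); the chelated magnesium enolate should react at carbon and the product leaves the equilibrium as the stabilised magnesium tetronate, while the ketone has C3 as its only enolisable position and attack on the C5 methyl ester would need a four-membered ring.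

Step 7
Reactants: 10 methyl (2R)-3-hydroxy-4-methoxy-5-oxo-2-[3-prenyl-4-(TIPS-oxy)benzyl]-2,5-dihydrofuran-2-carboxylate
Product: 11 methyl (2R)-4-methoxy-5-oxo-2-[3-prenyl-4-(TIPS-oxy)benzyl]-3-(trifluoromethylsulfonyloxy)-2,5-dihydrofuran-2-carboxylate
Conditions: Tf2O (1.2 equiv), i-Pr2NEt (1.5 equiv), CH2Cl2, −78 °C
Reagents that add atoms: trifluoromethanesulfonic anhydride O=S(=O)(OS(=O)(=O)C(F)(F)F)C(F)(F)F
Why: O-sulfonylation of a vinylogous carboxylic acid, in which the acidic C4 enol of the tetronic acid is the only free hydroxyl and should give the 4-triflate at low temperature.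

Step 8
Reactants: 11 methyl (2R)-4-methoxy-5-oxo-2-[3-prenyl-4-(TIPS-oxy)benzyl]-3-(trifluoromethylsulfonyloxy)-2,5-dihydrofuran-2-carboxylate; 12 [4-(TBS-oxy)phenyl]boronic acid
Product: 13 methyl (2R)-4-methoxy-5-oxo-2-[3-prenyl-4-(TIPS-oxy)benzyl]-3-[4-(TBS-oxy)phenyl]-2,5-dihydrofuran-2-carboxylate
Conditions: Pd(OAc)2 (5 mol %), 2-dicyclohexylphosphino-2',6'-dimethoxybiphenyl (10 mol %), K3PO4 (2 equiv), toluene/H2O (10:1), 50 °C
Reagents that add atoms: none
Why: Suzuki–Miyaura coupling, in which the electron-poor vinyl triflate adds oxidatively to zerovalent palladium, the biaryl phosphine copes with the tetrasubstituted alkene next to quaternary C5, and the silyl group on the boronic acid keeps a free phenoxide from displacing the triflate by addition–elimination at C4.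

Step 9
Reactants: 13 methyl (2R)-4-methoxy-5-oxo-2-[3-prenyl-4-(TIPS-oxy)benzyl]-3-[4-(TBS-oxy)phenyl]-2,5-dihydrofuran-2-carboxylate
Product: 14 methyl (2R)-2-(4-hydroxy-3-prenylbenzyl)-3-(4-hydroxyphenyl)-4-methoxy-5-oxo-2,5-dihydrofuran-2-carboxylate
Conditions: Bu4NF (2.5 equiv), AcOH (2.5 equiv), THF, 0 °C
Reagents that add atoms: none
Why: Fluoride-induced desilylation of both aryl silyl ethers, buffered with acetic acid so that the lactone, the methyl ester and the ortho-prenylphenol (which cyclises to a chroman under strong acid) should stay untouched.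

**Compound list**

1 | 4-hydroxybenzaldehyde | O=Cc1ccc(O)cc1 | starting material
2 | prenyl bromide (1-bromo-3-methylbut-2-ene) | CC(C)=CCBr | starting material
3 | 4-hydroxy-3-prenylbenzaldehyde | O=Cc1ccc(O)c(CC=C(C)C)c1 | intermediate
4 | 3-prenyl-4-(TIPS-oxy)benzaldehyde | O=Cc1ccc(O[Si](C(C)C)(C(C)C)C(C)C)c(CC=C(C)C)c1 | intermediate
5 | methyl 4-methoxy-3-oxobutanoate | COCC(=O)CC(=O)OC | starting material
6 | methyl 2-(methoxyacetyl)-3-[3-prenyl-4-(TIPS-oxy)phenyl]prop-2-enoate (alkylidene keto ester, alkene geometry not defined, not isolated) | COCC(=O)C(=Cc1ccc(O[Si](C(C)C)(C(C)C)C(C)C)c(CC=C(C)C)c1)C(=O)OC | intermediate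
7 | methyl 4-methoxy-3-oxo-2-[3-prenyl-4-(TIPS-oxy)benzyl]butanoate (racemic) | COCC(=O)C(Cc1ccc(O[Si](C(C)C)(C(C)C)C(C)C)c(CC=C(C)C)c1)C(=O)OC | intermediate
8 | methyl (2R)-2-hydroxy-4-methoxy-3-oxo-2-[3-prenyl-4-(TIPS-oxy)benzyl]butanoate | COC(=O)[C@](C(=O)COC)(Cc1ccc(O[Si](C(C)C)(C(C)C)C(C)C)c(CC=C(C)C)c1)O | intermediate
9 | methyl (2R)-4-methoxy-2-[(4-nitrophenoxy)carbonyloxy]-3-oxo-2-[3-prenyl-4-(TIPS-oxy)benzyl]butanoate | COC(=O)[C@](C(=O)COC)(Cc1ccc(O[Si](C(C)C)(C(C)C)C(C)C)c(CC=C(C)C)c1)OC(=O)Oc1ccc(cc1)[N+](=O)[O-] | intermediate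
10 | methyl (2R)-3-hydroxy-4-methoxy-5-oxo-2-[3-prenyl-4-(TIPS-oxy)benzyl]-2,5-dihydrofuran-2-carboxylate | COC(=O)[C@]1(Cc2ccc(O[Si](C(C)C)(C(C)C)C(C)C)c(CC=C(C)C)c2)OC(=O)C(OC)=C1O | intermediate
11 | methyl (2R)-4-methoxy-5-oxo-2-[3-prenyl-4-(TIPS-oxy)benzyl]-3-(trifluoromethylsulfonyloxy)-2,5-dihydrofuran-2-carboxylate | COC(=O)[C@]1(Cc2ccc(O[Si](C(C)C)(C(C)C)C(C)C)c(CC=C(C)C)c2)OC(=O)C(OC)=C1OS(=O)(=O)C(F)(F)F | intermediate
12 | [4-(TBS-oxy)phenyl]boronic acid | CC(C)(C)[Si](C)(C)Oc1ccc(cc1)B(O)O | starting material
13 | methyl (2R)-4-methoxy-5-oxo-2-[3-prenyl-4-(TIPS-oxy)benzyl]-3-[4-(TBS-oxy)phenyl]-2,5-dihydrofuran-2-carboxylate | COC(=O)[C@]1(Cc2ccc(O[Si](C(C)C)(C(C)C)C(C)C)c(CC=C(C)C)c2)OC(=O)C(OC)=C1c1ccc(O[Si](C)(C)C(C)(C)C)cc1 | intermediate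
14 | methyl (2R)-2-(4-hydroxy-3-prenylbenzyl)-3-(4-hydroxyphenyl)-4-methoxy-5-oxo-2,5-dihydrofuran-2-carboxylate | COC(=O)[C@]1(Cc2ccc(O)c(CC=C(C)C)c2)OC(=O)C(OC)=C1c1ccc(O)cc1 | target

**Count**

Total step count: 9. Longest linear sequence: 9 steps (1 to 14); compounds 2, 5 and 12 are commercially available and enter directly.

**Steps most likely to fail**

Step 6. The magnesium enolate may acylate on oxygen and not on carbon, which would close a five-membered enol carbonate in place of the tetronic acid. The fallback makes that O-acylation the first half of the ring closure; it sets out from 9 and comes back to the route at 10. Compound 9 is treated with Et3N alone (CH2Cl2, rt), so that the enol oxygen displaces 4-nitrophenoxide and gives the cyclic enol carbonate F1. F1 is then rearranged with catalytic 4-(pyrrolidin-1-yl)pyridine (THF, rt). The pyridine opens the carbonate to an acylpyridinium–enolate ion pair that recloses at carbon C3 (Steglich-type O-to-C carboxyl shift), which should give 10 after acidic work-up.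

Step 4. Facial selectivity in the oxygen transfer may be poor, because the substrate is an acyclic keto ester with a small methyl ester group. The fallback replaces asymmetric catalysis by resolution; it sets out from 7 and comes back at 8. Compound 7 is hydroxylated without a chiral ligand (the same oxaziridine, catalytic 1,8-diazabicyclo[5.4.0]undec-7-ene, CH2Cl2, rt) to the racemic alcohol F2. Its enantiomers are separated by preparative chromatography on a polysaccharide chiral stationary phase (supercritical CO2/MeOH). The (R)-enantiomer is 8; the (S)-enantiomer F3 is set aside.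

Step 1. O-alkylation and double alkylation of the ambident phenoxide may outrun the ortho C-prenylation. The fallback fixes the position with a halogen; it sets out from 1 and comes back at 4, so that step 2 is not needed. Bromination ortho to the hydroxyl (Br2, AcOH, rt) gives 3-bromo-4-hydroxybenzaldehyde F4. Silylation (TIPSCl, imidazole, DMF) gives 3-bromo-4-(TIPS-oxy)benzaldehyde F5. Stille coupling with tributyl(3-methylbut-2-en-1-yl)stannane (Pd(PPh3)4, DMF, 90 °C) then places the prenyl group on the brominated carbon and gives 4.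

**Further compounds**

F1 | step 6 | methyl (4R)-5-(methoxymethylidene)-2-oxo-4-[3-prenyl-4-(TIPS-oxy)benzyl]-1,3-dioxolane-4-carboxylate (cyclic enol carbonate, alkene geometry not defined) | COC=C1OC(=O)O[C@@]1(Cc2ccc(O[Si](C(C)C)(C(C)C)C(C)C)c(CC=C(C)C)c2)C(=O)OC
F2 | step 4 | methyl 2-hydroxy-4-methoxy-3-oxo-2-[3-prenyl-4-(TIPS-oxy)benzyl]butanoate (racemic) | COC(=O)C(O)(Cc1ccc(O[Si](C(C)C)(C(C)C)C(C)C)c(CC=C(C)C)c1)C(=O)COC
F3 | step 4 | methyl (2S)-2-hydroxy-4-methoxy-3-oxo-2-[3-prenyl-4-(TIPS-oxy)benzyl]butanoate | COC(=O)[C@@](C(=O)COC)(Cc1ccc(O[Si](C(C)C)(C(C)C)C(C)C)c(CC=C(C)C)c1)O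
F4 | step 1 | 3-bromo-4-hydroxybenzaldehyde | O=Cc1ccc(O)c(Br)c1
F5 | step 1 | 3-bromo-4-(TIPS-oxy)benzaldehyde | O=Cc1ccc(O[Si](C(C)C)(C(C)C)C(C)C)c(Br)c1
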